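**Numbering used throughout.** Target ring: C1 (alkynyl carbon), C2 (=CH), C3 (OAc), C4 (OMe), C5 (OH), C6 (OH). Compounds 1–12 are named with shikimate numbering (C1 bears the carboxyl group); compounds 13–15 and 23–25 with target numbering. Target C6, C5, C4, C3, C2, C1 = shikimate C1, C2, C3, C4, C5, C6.

## Analysis of the target

The target is a monocyclic cyclohex-1-ene whose C1 carries a 1,3-enyne chain, so that ring alkene, alkyne and exocyclic methylidene form a cross-conjugated dienyne; the chain continues through a doubly allylic CH2 to an (E)-alkene and a tertiary allylic alcohol. Four contiguous stereocentres, C3 to C6 (3S,4R,5S,6S in this ring numbering), carry four differently dressed oxygens: an acetate at C3, a methyl ether at C4 and free hydroxyls at C5 and C6. Their relative arrangement is 3,4-cis, 4,5-trans, 5,6-cis. Sensitive points are the allylic C3 acetate (hydrolysis, migration), the acid-labile tertiary allylic alcohol, the skipped diene and the dienyne, so strong acid, strong base and hydrogenation are ruled out once the side chain is attached. The difficulty lies less in the carbon skeleton than in regiochemistry: acetyl and methyl must each go to one specific oxygen of a tetrol, and the alkyne to one specific alkene carbon. The strategy rests on the fact that C4 (OMe) and C3 (OAc) have the configuration of C3 and C4 of shikimic acid, and that the shikimate C5 oxygen sits on the carbon that becomes alkene carbon C2. The shikimate C1=C2 alkene lies exactly where the C6/C5 cis-diol is required, and the carboxyl carbon on shikimate C1 can be excised to leave a C6 ketone.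

## Retrosynthetic reasoning

**Si–O at C5 (25 from 24).** The last operation only unmasks the C5 hydroxyl. Keeping it silylated until the end protects it through the oxidative and reductive steps, and the bulky silyl ether is also the group meant to steer the reduction at C6.

**C6–H (24 from 23).** The C6 carbinol is traced back to a ketone, because a C6 carbonyl is what makes the two preceding ring operations possible. The forward reaction must be a 1,2-selective hydride addition that places the new hydroxyl cis to the C5 oxygen and leaves the acetate and the dienyne alone.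

**C1–C(sp) (23 from 15 and 22).** Cutting the sp2–sp bond divides the molecule into a ring piece and a side-chain piece of similar size and keeps the acid- and base-sensitive chain out of all ring chemistry. An α-iodoenone such as 15 is an excellent electrophile for a Sonogashira coupling, so the forward step can run cold and under mild amine base.

**C1–I (15 from 14).** In enone 14 the α-carbon C1 is the only position that an amine-mediated addition–elimination iodination can reach, so the site of the later alkyne is fixed by the position of the carbonyl alone.

**C1=C2 and C6=O (14 from 12 through 13).** The ring alkene is traced back to β-elimination of the C2 acetate of ketone 13; the leaving group defines the regiochemistry. The C6 ketone in turn comes from acid 12 by oxidative decarboxylation of the α-hydroxy acid, which cuts the bond between C6 and the carboxyl carbon. The C3 acetate is not β to the ketone and is kept.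

**Protecting-group logic (12 from 11 from 10).** Hydrogenolysis of a benzyl ester is allowed at this stage because the ring contains no alkene. The C5 hydroxyl is silylated beforehand so that the oxidant meets an α-hydroxy acid and not a vicinal diol.

**Two C–O bonds at C5 and C6 (10 from 9), the key disconnection.** Both oxygens are removed together to give the shikimate alkene of 9. The forward osmium-catalysed dihydroxylation must add on the face opposite the allylic C4 methoxy group; the C5 centre is kept and the C6 carbinol serves only as a handle for the decarboxylation.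

**Hydroxyl differentiation (9 from 8, 7, 4, 3 and 1).** The three hydroxyls of shikimic acid 1 are told apart by their geometry. The trans-diol is tied up as a butanediacetal in 3, the one hydroxyl left (the future C4 oxygen) is methylated in 4, and after removal of the acetal the two freed hydroxyls of 8 are acetylated. The benzyl ester is introduced from benzyl bromide 5 only at the stage of 7, after the acetal formation, because that step runs in an acidic alcohol medium in which a benzyl ester would be exchanged.

**Side chain (22 from 21, 19 and 20; 19 from 17 and 18; 17 from 16).** The terminal alkyne is traced back to trimethylsilylacetylene 20 and vinyl bromide 19. The skipped diene 19 is cut at the CH2–CH= bond, because 2,3-dibromopropene 18 delivers the allylic electrophile and the vinyl bromide in one reagent. The (E)-alkenyl boronate 17 comes from 2-methylbut-3-yn-2-ol 16 by a syn borylation–protonation that fixes the alkene geometry.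

## Alternatives that were turned down

**Alternative 1:** The ring alkene C1=C2 is disconnected by ring-closing metathesis. The C2-symmetric 1,7-diene A2 would come from diethyl L-tartrate A1 by two-directional vinylation, and a ruthenium alkylidene catalyst would close it to the conduritol E acetonide A3 with loss of ethene.
- For: the ring is reached in very few steps, closure of a cyclohexene by metathesis is about as dependable as a ring closure gets, and the twofold axis makes the first monofunctionalisation (for example of one of the two homotopic allylic hydroxyls) free of any regiochemical problem.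
- Against: the symmetry must then be broken three times in a fixed order. The alkyne has to go onto the alkene carbon next to the free allylic hydroxyl, which again means enone, iodination, coupling and a hydride reduction with the same facial question as in the chosen route. The methyl group must finally be placed on O4 and not on O5 of a freed diol that has no intrinsic bias and sits next to a migration-prone acetate. The double vinylation must also set two carbinol centres with the same sense.
- Comparison: on ring construction this alternative is stronger than the osmylation of an electron-poor alkene. The chosen route offers in its place a substrate in which the oxygen to be methylated is the only free hydroxyl of 3, so no selective etherification is ever asked for.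

**Alternative 2:** The C1–C6 bond is disconnected. The (Z)-bromoenyne aldehyde A5, built from L-arabinose A4, would be cyclised by a Nozaki–Hiyama–Kishi reaction (stoichiometric divalent chromium, catalytic divalent nickel) to the alkynyl cyclohexenol A6.
- For: the alkyne is already on C1 when the ring forms, the C6 carbinol is made directly without any ketone on the ring, and the conditions tolerate silyl ethers and alkynes.
- Against: the C6 configuration depends on 1,2-induction from an α-silyloxy aldehyde, which is no better assured than a hydride addition. A5 requires a long linear sequence from A4 (differentiation of three hydroxyls, chain extension, stereodefined bromoenyne). The two identical silyl ethers at C3 and C5 of A6 must later be distinguished to acetylate O3 alone beside two other hydroxyls. The silyl-capped alkyne must still be unmasked and joined to bromodiene 19, so the side chain is attached late in any case. Divalent chromium is needed in excess.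
- Comparison: this route is stronger in avoiding oxidation-state changes on the ring. The chosen route offers a far shorter path to a fully differentiated oxygen pattern (five steps to 9).

**Alternative 3:** The ring C2–C3 bond is disconnected by a Ferrier carbocyclization. The hex-5-enopyranoside A8, made from D-galactose A7, would be hydrated under catalysis by a divalent mercury salt, and the resulting keto-aldehyde would close by aldol reaction to the β-hydroxy ketone A9.
- For: the C4 methyl ether and the C5/C6 cis-diol come directly from the sugar (its cis-3,4-diol takes an acetonide naturally), so C6 is not created by a late reduction. On this point the alternative is stronger than the chosen route.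
- Against: the carbonyl of A9 lies at C1 and not at C6. It would have to be converted into the alkynyl-bearing C1=C2 alkene through an enol derivative formed toward C2, yet that enolate has the C3 oxygen in the β-position, and β-elimination to the C2=C3 enone is the usual fate of such ketones; enolisation toward C6 competes as well. Several protecting-group steps are needed to reach A8, and a mercury salt is used.
- Comparison: A9 secures more stereocentres from the chiral pool. The chosen route offers in its place a carbonyl at C6, where it activates C1 for iodination, and it uses the same β-elimination tendency productively, since the leaving group is the C2 acetate and the alkene formed is the required one.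

Key step: step 6

**Remark on the chemistry.** The two acetal carbons of the butanediacetal are drawn (S,S), the arrangement with both methoxy groups axial; they are removed in step 4 and have no bearing on the target.

## Route

Step 1
Reactants: 1 shikimic acid
Product: 3 methyl 4,5-O-[(2S,3S)-2,3-dimethoxybutane-2,3-diyl]shikimate, via methyl shikimate 2 (not isolated)
Conditions: MeOH, CSA (cat.), reflux; then butane-2,3-dione, HC(OMe)3, reflux
Reagents that add atoms: methanol CO; butane-2,3-dione CC(=O)C(C)=O; trimethyl orthoformate COC(OC)OC
Why: Fischer esterification followed by thermodynamic diacetal formation; the six-membered bis-acetal forms only across the trans-diequatorial 4,5-diol, so the pseudoaxial allylic 3-OH stays free. The orthoformate removes water and drives both equilibria.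

Step 2
Reactants: 3 methyl 4,5-O-[(2S,3S)-2,3-dimethoxybutane-2,3-diyl]shikimate
Product: 4 methyl 4,5-O-[(2S,3S)-2,3-dimethoxybutane-2,3-diyl]-3-O-methylshikimate
Conditions: MeI (excess), Ag2O, 4 Å MS, MeCN, 40 °C, dark
Reagents that add atoms: iodomethane CI
Why: Purdie methylation of the only free hydroxyl; the neutral silver-assisted conditions avoid an alkoxide next to the enoate and so avoid elimination toward an aromatic ring.

Step 3
Reactants: 4 methyl 4,5-O-[(2S,3S)-2,3-dimethoxybutane-2,3-diyl]-3-O-methylshikimate; 5 benzyl bromide
Product: 7 benzyl 4,5-O-[(2S,3S)-2,3-dimethoxybutane-2,3-diyl]-3-O-methylshikimate, via lithium carboxylate 6 (not isolated)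
Conditions: LiOH·H2O, THF/H2O (3:1), rt; evaporate; BnBr, Bu4NI (cat.), DMF, rt
Reagents that add atoms: lithium hydroxide [Li+].[OH-]
Why: Saponification and SN2 O-alkylation of the carboxylate; acetal and methyl ether are inert to both. The ester is changed here, while no acetate is present, so that the carboxyl group can later be freed by hydrogenolysis without touching the acetates.

Step 4
Reactants: 7 benzyl 4,5-O-[(2S,3S)-2,3-dimethoxybutane-2,3-diyl]-3-O-methylshikimate
Product: 8 benzyl 3-O-methylshikimate
Conditions: TFA/H2O (9:1), rt, short reaction time
Reagents that add atoms: none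
Why: Acid hydrolysis of the bis-acetal; benzyl ester and methyl ether survive, and the allylic ether does not ionise because the derived cation would be cross-conjugated with the ester.

Step 5
Reactants: 8 benzyl 3-O-methylshikimate
Product: 9 benzyl 4,5-di-O-acetyl-3-O-methylshikimate
Conditions: Ac2O, pyridine, DMAP (cat.), CH2Cl2, 0 °C → rt
Reagents that add atoms: acetic anhydride CC(=O)OC(C)=O
Why: Standard acylation of two secondary hydroxyls; the 4-acetate is the one that stays in the target and the 5-acetate is the later leaving group.

Step 6
Reactants: 9 benzyl 4,5-di-O-acetyl-3-O-methylshikimate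
Product: 10 benzyl 4,5-di-O-acetyl-1,2-dihydroxy-3-O-methyl-1,2-dihydroshikimate (1-OH and 2-OH cis to each other and trans to 3-OMe)
Conditions: OsO4 (5 mol %), NMO (2 equiv), citric acid (1 equiv), t-BuOH/H2O (1:1), rt
Reagents that add atoms: osmium tetroxide O=[Os](=O)(=O)=O; N-methylmorpholine N-oxide C[N+]1([O-])CCOCC1
Why: OsO4 adds suprafacially across the C1=C2 enoate alkene by [3+2] cycloaddition, the osmate ester of hexavalent osmium is hydrolysed, and NMO returns the metal to octavalent osmium. The closest known reaction type is the catalytic OsO4/NMO cis-dihydroxylation of cyclic allylic ethers and of shikimate esters, which takes place anti to the allylic oxygen. No ring is closed; two C–O bonds are formed. The new C2 centre (target C5) is controlled by the 3-methoxy group: in the half-chair with both acetates equatorial this group is pseudoaxial and shields its own face, so osmium approaches from the opposite side. The new C1 centre is set cis to it by the suprafacial nature of the addition and is erased again in step 9. The selectivity required is facial only, since the substrate has a single alkene. Citric acid keeps the medium acidic, which speeds hydrolysis of the osmate ester of this electron-poor alkene and suppresses hydrolysis or migration of the acetates.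

Step 7
Reactants: 10 benzyl 4,5-di-O-acetyl-1,2-dihydroxy-3-O-methyl-1,2-dihydroshikimate
Product: 11 benzyl 4,5-di-O-acetyl-2-O-(tert-butyldimethylsilyl)-1,2-dihydroxy-3-O-methyl-1,2-dihydroshikimate
Conditions: TBSOTf (1.2 equiv), 2,6-lutidine, CH2Cl2, −78 → −20 °C
Reagents that add atoms: tert-butyldimethylsilyl trifluoromethanesulfonate CC(C)(C)[Si](C)(C)OS(=O)(=O)C(F)(F)F
Why: Silylation of the secondary hydroxyl in preference to the tertiary, electron-poor α-hydroxy ester hydroxyl. The ether prevents glycol cleavage in step 9 and later directs the reduction in step 16.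

Step 8
Reactants: 11 benzyl 4,5-di-O-acetyl-2-O-(tert-butyldimethylsilyl)-1,2-dihydroxy-3-O-methyl-1,2-dihydroshikimate
Product: 12 4,5-di-O-acetyl-2-O-(tert-butyldimethylsilyl)-1,2-dihydroxy-3-O-methyl-1,2-dihydroshikimic acid
Conditions: H2 (1 atm), 10% Pd/C, EtOAc, rt
Reagents that add atoms: none
Why: Hydrogenolysis of the benzyl ester; the ring is saturated at this stage, and acetates and the silyl ether are inert in ethyl acetate.

Step 9
Reactants: 12 4,5-di-O-acetyl-2-O-(tert-butyldimethylsilyl)-1,2-dihydroxy-3-O-methyl-1,2-dihydroshikimic acid
Product: 14 3-acetoxy-5-(tert-butyldimethylsilyloxy)-4-methoxycyclohex-1-en-6-one (3-OAc cis to 4-OMe; 5-OSi trans to 4-OMe), via β-acetoxy ketone 13 (not isolated)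
Conditions: Pb(OAc)4 (1.1 equiv), CH2Cl2, 0 °C; then Et3N (3 equiv), 0 °C → rt
Reagents that add atoms: none
Why: Oxidative decarboxylation of an α-hydroxy acid: carboxylate and tertiary hydroxyl bind tetravalent lead, and a two-electron fragmentation gives the C6 ketone, CO2 and divalent lead. The acetate on C2 is then β to the ketone and leaves by E1cB through the enolate of the C1 methylene group. The C3 acetate is γ and stays, and enolisation toward C5 is slower and would only expel a poor methoxide leaving group.

Step 10
Reactants: 14 3-acetoxy-5-(tert-butyldimethylsilyloxy)-4-methoxycyclohex-1-en-6-one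
Product: 15 3-acetoxy-5-(tert-butyldimethylsilyloxy)-1-iodo-4-methoxycyclohex-1-en-6-one
Conditions: I2 (2 equiv), pyridine/CH2Cl2 (1:1), 0 °C → rt
Reagents that add atoms: iodine II
Why: α-Iodination of an enone by Baylis–Hillman-type conjugate addition of pyridine, iodination of the enolate at C1 and loss of pyridine; no other carbon of the molecule is nucleophilic under these conditions.

Step 11
Reactants: 16 2-methylbut-3-yn-2-ol
Product: 17 (E)-2-methyl-4-(4,4,5,5-tetramethyl-1,3,2-dioxaborolan-2-yl)but-3-en-2-ol
Conditions: B2pin2 (1.1 equiv), CuCl (3 mol %), Xantphos (3 mol %), NaOt-Bu (6 mol %), MeOH (2 equiv), THF, rt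
Reagents that add atoms: bis(pinacolato)diboron CC1(C)OB(OC1(C)C)B1OC(C)(C)C(C)(C)O1
Why: Copper-catalysed borylation–protonation of a terminal alkyne: syn addition of the boryl-copper species puts boron on the terminal carbon, away from the bulky carbinol, and protonation by methanol gives the (E)-alkenyl boronate; the free tertiary hydroxyl is tolerated.

Step 12
Reactants: 17 (E)-2-methyl-4-(4,4,5,5-tetramethyl-1,3,2-dioxaborolan-2-yl)but-3-en-2-ol; 18 2,3-dibromopropene
Product: 19 (E)-6-bromo-2-methylhepta-3,6-dien-2-ol
Conditions: 18 (2 equiv), Pd(PPh3)4 (5 mol %), K2CO3 (2 equiv), THF/H2O (5:1), 50 °C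
Reagents that add atoms: none
Why: Suzuki–Miyaura coupling of an alkenyl boronate with an allylic bromide; zerovalent palladium inserts into the allylic C–Br bond much faster than into the vinylic one, and both ends of the 2-bromoallyl unit are CH2, so either terminus gives the same 1,4-diene. The alkene geometry of 17 is retained.

Step 13
Reactants: 19 (E)-6-bromo-2-methylhepta-3,6-dien-2-ol; 20 trimethylsilylacetylene
Product: 21 (E)-2-methyl-6-methylidene-8-(trimethylsilyl)oct-3-en-7-yn-2-ol
Conditions: PdCl2(PPh3)2 (3 mol %), CuI (6 mol %), Et3N, 50 °C
Reagents that add atoms: none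
Why: Sonogashira coupling of a 2-bromo-1-alkene; the silyl cap prevents double coupling and homocoupling of acetylene.

Step 14
Reactants: 21 (E)-2-methyl-6-methylidene-8-(trimethylsilyl)oct-3-en-7-yn-2-ol
Product: 22 (E)-2-methyl-6-methylideneoct-3-en-7-yn-2-ol
Conditions: K2CO3 (0.2 equiv), MeOH, 0 °C → rt
Reagents that add atoms: none
Why: Methanolysis of the C(sp)–Si bond under catalytic carbonate, mild enough not to move the skipped diene into conjugation.

Step 15
Reactants: 15 3-acetoxy-5-(tert-butyldimethylsilyloxy)-1-iodo-4-methoxycyclohex-1-en-6-one; 22 (E)-2-methyl-6-methylideneoct-3-en-7-yn-2-ol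
Product: 23 3-acetoxy-5-(tert-butyldimethylsilyloxy)-4-methoxy-1-[(5E)-7-hydroxy-7-methyl-3-methylideneoct-5-en-1-yn-1-yl]cyclohex-1-en-6-one
Conditions: PdCl2(PPh3)2 (5 mol %), CuI (10 mol %), i-Pr2NH (3 equiv), THF (degassed), 0 °C → rt
Reagents that add atoms: none
Why: Sonogashira coupling of an α-iodoenone, whose electron-poor C–I bond undergoes oxidative addition at or below room temperature, so the base-sensitive γ-acetoxy enone is exposed only to a hindered secondary amine in the cold.

Step 16
Reactants: 23 3-acetoxy-5-(tert-butyldimethylsilyloxy)-4-methoxy-1-[(5E)-7-hydroxy-7-methyl-3-methylideneoct-5-en-1-yn-1-yl]cyclohex-1-en-6-one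
Product: 24 3-acetoxy-5-(tert-butyldimethylsilyloxy)-6-hydroxy-4-methoxy-1-[(5E)-7-hydroxy-7-methyl-3-methylideneoct-5-en-1-yn-1-yl]cyclohex-1-ene (6-OH cis to 5-OSi)
Conditions: NaBH4 (1.2 equiv), CeCl3·7H2O (1.2 equiv), MeOH, −78 °C
Reagents that add atoms: none
Why: Luche reduction, 1,2-selective for the enone carbonyl and cold enough to spare the acetate. The C5 silyloxy group and its trans neighbour, the C4 methoxy group, are expected to sit diaxial, which removes their gauche repulsion and the dipole clash of an equatorial C–O bond with the carbonyl. Under these non-chelating conditions hydride should add anti to the bulky axial C5–O bond, which places the new C6 hydroxyl cis to the C5 oxygen.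

Step 17
Reactants: 24 3-acetoxy-5-(tert-butyldimethylsilyloxy)-6-hydroxy-4-methoxy-1-[(5E)-7-hydroxy-7-methyl-3-methylideneoct-5-en-1-yn-1-yl]cyclohex-1-ene
Product: 25 (3S,4R,5S,6S)-3-acetoxy-5,6-dihydroxy-4-methoxy-1-[(5E)-7-hydroxy-7-methyl-3-methylideneoct-5-en-1-yn-1-yl]cyclohex-1-ene (CNP0546270.2)
Conditions: HF·pyridine, pyridine, THF, 0 °C → rt
Reagents that add atoms: none
Why: Fluoride cleavage of the silyl ether in a pyridine-buffered medium that neither ionises the tertiary allylic alcohol nor hydrolyses the acetate. The freed C5 hydroxyl is trans-1,3 to the C3 acetate and its neighbour C4 carries a methyl ether, so no acyl migration path is open.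

## Compound list

1 | shikimic acid | C1[C@@H](O)[C@H](O)[C@H](O)C=C1C(=O)O | starting material
2 | methyl shikimate | C1[C@@H](O)[C@H](O)[C@H](O)C=C1C(=O)OC | intermediate (not isolated)
3 | methyl 4,5-O-[(2S,3S)-2,3-dimethoxybutane-2,3-diyl]shikimate | C1[C@H]2O[C@](C)(OC)[C@@](C)(OC)O[C@@H]2[C@H](O)C=C1C(=O)OC | intermediate
4 | methyl 4,5-O-[(2S,3S)-2,3-dimethoxybutane-2,3-diyl]-3-O-methylshikimate | C1[C@H]2O[C@](C)(OC)[C@@](C)(OC)O[C@@H]2[C@H](OC)C=C1C(=O)OC | intermediate
5 | benzyl bromide | BrCc1ccccc1 | starting material
6 | lithium 4,5-O-[(2S,3S)-2,3-dimethoxybutane-2,3-diyl]-3-O-methylshikimate | C1[C@H]2O[C@](C)(OC)[C@@](C)(OC)O[C@@H]2[C@H](OC)C=C1C(=O)[O-].[Li+] | intermediate (not isolated)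
7 | benzyl 4,5-O-[(2S,3S)-2,3-dimethoxybutane-2,3-diyl]-3-O-methylshikimate | C1[C@H]2O[C@](C)(OC)[C@@](C)(OC)O[C@@H]2[C@H](OC)C=C1C(=O)OCc3ccccc3 | intermediate
8 | benzyl 3-O-methylshikimate | C1[C@@H](O)[C@H](O)[C@H](OC)C=C1C(=O)OCc1ccccc1 | intermediate
9 | benzyl 4,5-di-O-acetyl-3-O-methylshikimate | C1[C@@H](OC(C)=O)[C@H](OC(C)=O)[C@H](OC)C=C1C(=O)OCc1ccccc1 | intermediate
10 | benzyl 4,5-di-O-acetyl-1,2-dihydroxy-3-O-methyl-1,2-dihydroshikimate (1-OH, 2-OH cis; both trans to 3-OMe) | C1[C@@H](OC(C)=O)[C@H](OC(C)=O)[C@H](OC)[C@@H](O)[C@@]1(C(=O)OCc2ccccc2)O | intermediate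
11 | benzyl 4,5-di-O-acetyl-2-O-(tert-butyldimethylsilyl)-1,2-dihydroxy-3-O-methyl-1,2-dihydroshikimate | C1[C@@H](OC(C)=O)[C@H](OC(C)=O)[C@H](OC)[C@@H](O[Si](C)(C)C(C)(C)C)[C@@]1(C(=O)OCc2ccccc2)O | intermediate
12 | 4,5-di-O-acetyl-2-O-(tert-butyldimethylsilyl)-1,2-dihydroxy-3-O-methyl-1,2-dihydroshikimic acid | C1[C@@H](OC(C)=O)[C@H](OC(C)=O)[C@H](OC)[C@@H](O[Si](C)(C)C(C)(C)C)[C@@]1(C(=O)O)O | intermediate
13 | 2,3-diacetoxy-5-(tert-butyldimethylsilyloxy)-4-methoxycyclohexan-6-one (2-OAc trans to 3-OAc; 3-OAc cis to 4-OMe; 5-OSi trans to 4-OMe) | C1[C@@H](OC(C)=O)[C@H](OC(C)=O)[C@H](OC)[C@@H](O[Si](C)(C)C(C)(C)C)C1=O | intermediate (not isolated)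
14 | 3-acetoxy-5-(tert-butyldimethylsilyloxy)-4-methoxycyclohex-1-en-6-one | C1=C[C@H](OC(C)=O)[C@H](OC)[C@@H](O[Si](C)(C)C(C)(C)C)C1=O | intermediate
15 | 3-acetoxy-5-(tert-butyldimethylsilyloxy)-1-iodo-4-methoxycyclohex-1-en-6-one | IC1=C[C@H](OC(C)=O)[C@H](OC)[C@@H](O[Si](C)(C)C(C)(C)C)C1=O | intermediate
16 | 2-methylbut-3-yn-2-ol | C#CC(C)(C)O | starting material
17 | (E)-2-methyl-4-(4,4,5,5-tetramethyl-1,3,2-dioxaborolan-2-yl)but-3-en-2-ol | CC(C)(O)/C=C/B1OC(C)(C)C(C)(C)O1 | intermediate
18 | 2,3-dibromopropene | C=C(Br)CBr | starting material
19 | (E)-6-bromo-2-methylhepta-3,6-dien-2-ol | C=C(Br)C/C=C/C(C)(C)O | intermediate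
20 | trimethylsilylacetylene | C#C[Si](C)(C)C | starting material
21 | (E)-2-methyl-6-methylidene-8-(trimethylsilyl)oct-3-en-7-yn-2-ol | C[Si](C)(C)C#CC(=C)C/C=C/C(C)(C)O | intermediate
22 | (E)-2-methyl-6-methylideneoct-3-en-7-yn-2-ol | C#CC(=C)C/C=C/C(C)(C)O | intermediate
23 | 3-acetoxy-5-(tert-butyldimethylsilyloxy)-4-methoxy-1-[(5E)-7-hydroxy-7-methyl-3-methylideneoct-5-en-1-yn-1-yl]cyclohex-1-en-6-one | C=C(C#CC1=C[C@H](OC(C)=O)[C@H](OC)[C@@H](O[Si](C)(C)C(C)(C)C)C1=O)C/C=C/C(C)(C)O | intermediate
24 | 3-acetoxy-5-(tert-butyldimethylsilyloxy)-6-hydroxy-4-methoxy-1-[(5E)-7-hydroxy-7-methyl-3-methylideneoct-5-en-1-yn-1-yl]cyclohex-1-ene (6-OH cis to 5-OSi) | C=C(C#CC1=C[C@H](OC(C)=O)[C@H](OC)[C@@H](O[Si](C)(C)C(C)(C)C)[C@H]1O)C/C=C/C(C)(C)O | intermediate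
25 | (3S,4R,5S,6S)-3-acetoxy-5,6-dihydroxy-4-methoxy-1-[(5E)-7-hydroxy-7-methyl-3-methylideneoct-5-en-1-yn-1-yl]cyclohex-1-ene (CNP0546270.2) | C=C(C#CC1=C[C@H](OC(C)=O)[C@H](OC)[C@@H](O)[C@H]1O)C/C=C/C(C)(C)O | target

## Step count and risk

Total step count: 17. Longest linear sequence: 13 steps (steps 1–10 and 15–17, from shikimic acid 1); the side chain takes 4 steps (11–14).

**Step 6 (key step).** The enoate alkene is trisubstituted and electron-poor, so slow osmylation and incomplete conversion are the most likely problems. Facial selectivity could also erode if the ring populates the half-chair with both acetates axial, and the acetates could migrate or hydrolyse in the aqueous amine oxide medium. Fallback: the dihydroxylation is moved one stage earlier, onto the conformationally locked trans-fused acetal, where no acetate is present. Setting out from 7, the same OsO4/NMO oxidation should give benzyl 4,5-O-[(2S,3S)-2,3-dimethoxybutane-2,3-diyl]-1,2-dihydroxy-3-O-methyl-1,2-dihydroshikimate F1; TBSOTf/2,6-lutidine silylates the secondary hydroxyl to the silyl ether F2; brief TFA/H2O at 0 °C removes the acetal to give the 4,5-diol F3; and Ac2O/pyridine without DMAP acetylates the two secondary hydroxyls but not the tertiary one, which returns the route to 11.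

**Step 16.** Poor or reversed facial selectivity is the main danger: if the ring reacts through the conformer with equatorial C5 and C4 substituents, or if the axial C4 methoxy group hinders the intended trajectory, hydride adds from the other face and the C6 epimer results. Fallback: the other face is accepted and C6 is inverted. Setting out from 23, the reduction gives the C6-epimeric alcohol F4 (6-OH trans to 5-OSi); a Mitsunobu reaction (PPh3, diisopropyl azodicarboxylate, chloroacetic acid, THF, 0 °C) inverts the secondary allylic centre to the chloroacetate F5 and leaves the tertiary alcohol untouched; thiourea/NaHCO3 in ethanol then removes the chloroacetyl group selectively beside the C3 acetate and returns to 24.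

**Step 9.** Misdirected enolisation is the main concern: under base the ketone could enolise toward C5, with epimerisation of the α-silyloxy centre or loss of the C4 methoxy group and subsequent aromatisation; over-oxidation by the lead reagent is a second risk. Fallback: the carboxyl carbon is removed by reduction and glycol cleavage under neutral conditions. Setting out from 12, BH3·SMe2 (THF, 0 °C → rt) reduces the carboxylic acid in the presence of the acetates to the hydroxymethyl carbinol F6, and NaIO4 (THF/H2O, pH 7) cleaves this 1,2-diol to ketone 13, which is then treated with Et3N as in step 9 to reach 14.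

**Step 12.** Loss of chemoselectivity (a second coupling at the vinylic bromide), base-induced migration of the skipped diene into conjugation, and hydrolysis of the allylic bromide are the likely failure modes. Fallback: the (E)-alkene is made by cross-metathesis instead of being carried in from a boronate. Setting out from 18, CH2=CHMgBr with catalytic CuI (THF, −20 °C) gives 2-bromopenta-1,4-diene F7, and cross-metathesis of F7 with excess 2-methylbut-3-en-2-ol using the second-generation Grubbs catalyst RuCl2(=CHPh)(H2IMes)(PCy3) (CH2Cl2, 40 °C) returns to 19; the 2-bromoalkene does not take part in metathesis.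

**Step 15.** Amine-induced degradation of the γ-acetoxy α-iodoenone (elimination and aromatisation), reductive loss of iodine and oxidative homocoupling of 22 are the risks. Fallback: the order of coupling and reduction is reversed, so that no enone is exposed to amine and copper. Setting out from 15, reduction under the conditions of step 16 gives the iodo allylic alcohol F8 (3-acetoxy-5-(tert-butyldimethylsilyloxy)-6-hydroxy-1-iodo-4-methoxycyclohex-1-ene), and Sonogashira coupling of F8 with 22 under the conditions of step 15 returns directly to 24.

## Further compounds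

F1 | step 6 | benzyl 4,5-O-[(2S,3S)-2,3-dimethoxybutane-2,3-diyl]-1,2-dihydroxy-3-O-methyl-1,2-dihydroshikimate | C1[C@H]2O[C@](C)(OC)[C@@](C)(OC)O[C@@H]2[C@H](OC)[C@@H](O)[C@@]1(C(=O)OCc3ccccc3)O
F2 | step 6 | benzyl 2-O-(tert-butyldimethylsilyl)-4,5-O-[(2S,3S)-2,3-dimethoxybutane-2,3-diyl]-1,2-dihydroxy-3-O-methyl-1,2-dihydroshikimate | C1[C@H]2O[C@](C)(OC)[C@@](C)(OC)O[C@@H]2[C@H](OC)[C@@H](O[Si](C)(C)C(C)(C)C)[C@@]1(C(=O)OCc3ccccc3)O
F3 | step 6 | benzyl 2-O-(tert-butyldimethylsilyl)-1,2-dihydroxy-3-O-methyl-1,2-dihydroshikimate | C1[C@@H](O)[C@H](O)[C@H](OC)[C@@H](O[Si](C)(C)C(C)(C)C)[C@@]1(C(=O)OCc2ccccc2)O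
F4 | step 16 | C6 epimer of 24 (6-OH trans to 5-OSi) | C=C(C#CC1=C[C@H](OC(C)=O)[C@H](OC)[C@@H](O[Si](C)(C)C(C)(C)C)[C@@H]1O)C/C=C/C(C)(C)O
F5 | step 16 | 6-O-chloroacetyl derivative of 24 | C=C(C#CC1=C[C@H](OC(C)=O)[C@H](OC)[C@@H](O[Si](C)(C)C(C)(C)C)[C@H]1OC(=O)CCl)C/C=C/C(C)(C)O
F6 | step 9 | 2,3-diacetoxy-5-(tert-butyldimethylsilyloxy)-6-(hydroxymethyl)-4-methoxycyclohexan-6-ol | C1[C@@H](OC(C)=O)[C@H](OC(C)=O)[C@H](OC)[C@@H](O[Si](C)(C)C(C)(C)C)[C@@]1(CO)O
F7 | step 12 | 2-bromopenta-1,4-diene | C=CCC(Br)=C
F8 | step 15 | 3-acetoxy-5-(tert-butyldimethylsilyloxy)-6-hydroxy-1-iodo-4-methoxycyclohex-1-ene (6-OH cis to 5-OSi) | IC1=C[C@H](OC(C)=O)[C@H](OC)[C@@H](O[Si](C)(C)C(C)(C)C)[C@H]1O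
A1 | alternative 1 | diethyl L-tartrate | CCOC(=O)[C@H](O)[C@@H](O)C(=O)OCC
A2 | alternative 1 | 4,5-O-isopropylideneocta-1,7-diene-3,4,5,6-tetrol (C2-symmetric; stereocentres as in A3) | C=C[C@H](O)[C@H](O2)[C@@H](OC2(C)C)[C@H](C=C)O
A3 | alternative 1 | 4,5-O-isopropylidenecyclohex-1-ene-3,4,5,6-tetrol (conduritol E acetonide) | C1=C[C@H](O)[C@H](O2)[C@@H](OC2(C)C)[C@H]1O
A4 | alternative 2 | L-arabinose (open-chain form) | O=C[C@H](O)[C@@H](O)[C@@H](O)CO
A5 | alternative 2 | (Z)-6-bromo-2,4-bis(tert-butyldimethylsilyloxy)-3-methoxy-8-(triisopropylsilyl)oct-5-en-7-ynal | CC(C)[Si](C(C)C)(C(C)C)C#C/C(Br)=C/[C@H](O[Si](C)(C)C(C)(C)C)[C@H](OC)[C@@H](O[Si](C)(C)C(C)(C)C)C=O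
A6 | alternative 2 | 1-(triisopropylsilylethynyl)-3,5-bis(tert-butyldimethylsilyloxy)-4-methoxycyclohex-1-en-6-ol | CC(C)[Si](C(C)C)(C(C)C)C#CC1=C[C@H](O[Si](C)(C)C(C)(C)C)[C@H](OC)[C@@H](O[Si](C)(C)C(C)(C)C)[C@H]1O
A7 | alternative 3 | D-galactose (open-chain form) | O=C[C@H](O)[C@@H](O)[C@@H](O)[C@H](O)CO
A8 | alternative 3 | methyl 6-deoxy-3,4-O-isopropylidene-2-O-methyl-β-L-arabino-hex-5-enopyranoside | C=C1O[C@H](OC)[C@H](OC)[C@@H](O2)[C@H]1OC2(C)C
A9 | alternative 3 | 3-hydroxy-4-methoxy-5,6-O-isopropylidenedioxycyclohexanone (ketone at ring C1) | O=C1C[C@H](O)[C@H](OC)[C@@H](O2)[C@H]1OC2(C)C
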